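**Retrosynthetic overview**

1. The target is traced back to the silyl-protected hydroxy ester 25 and 4-methylpent-3-enoic acid (Mitsunobu esterification, fluoride deprotection last). The C8 carboxyl comes from an aryl bromide (Pd/CO), and the C4 methyl from a trans-selective AlMe3 substitution of a benzylic alcohol.
2. Side-chain carbons C3'–C6' are attached by alkylating the α-sulfinyl carbon C2' of a temporary thiolane S-oxide that links C2' to C2. Nickel boride then removes the sulfur, leaving C2–H and C2'–H.
3. Ring B and the temporary thiolane form in one photochemical operation, an intramolecular photoenolization/Diels–Alder reaction of an o-alkylbenzaldehyde whose vinyl sulfoxide is tethered through sulfur to C2'. The vinyl group supplies C2–C3, and the bonds C1–C2 and C3–C4 form together.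
4. Enabling feature: C4 and C1 are benzylic carbons on the adjacent ring A atoms C4a and C8a. With C4 as an aldehyde, its excited oxygen abstracts a C1–H through a six-membered transition state (O=C4–C4a=C8a–C1–H). This dearomatizes ring A to the diene C4=C4a–C8a=C1, whose termini are the two carbons to be bonded.
5. Ring order: ring A is bought, ring B and the thiolane form in step 6, and the thiolane is opened in step 11. C1' and C5' come from the two enantiomers of 3-bromo-2-methylpropan-1-ol, C1 from step 6 and C4 from step 13.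

Key step: step 6

Locants used below: tetralin ring of the target C1 (bears the side chain), C2, C3, C4 (bears the methyl), C5 (OH), C8 (CO2H), ring fusion C4a/C8a; side chain C1' to C6' counted from the ring; ring A is the arene, ring B the saturated ring.

Remark: compounds 10–12 and 18–20 are carried as mixtures at sulfur (and at C2 and C2' where these are stereogenic); all three centres are cleared in step 11, so the SMILES leave them undefined.

**Route**

Step 1
Reactants: 1 2-bromo-6-hydroxybenzaldehyde
Product: 2 2-bromo-6-[(triisopropylsilyl)oxy]benzaldehyde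
Conditions: TIPSCl, imidazole, DMF, 0 → 23 °C
Reagents that add atoms: triisopropylsilyl chloride, CC(C)[Si](Cl)(C(C)C)C(C)C
Why: Imidazole-mediated silyl ether formation masks the phenol, which would otherwise quench the organozinc reagent and suppress photoenolization, and the bulky group later shields the ortho position in step 12; no stereocentre is involved.

Step 2
Reactants: 3 (2R)-3-bromo-2-methylpropan-1-ol; 4 vinylmagnesium bromide
Product: 6 (2R)-3-(ethenylsulfanyl)-2-methylpropan-1-ol, via bromomagnesium ethenethiolate 5 (not isolated)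
Conditions: 4, S8, THF, 0 °C; then 3, DMF, 50 °C
Reagents that add atoms: octasulfur, S1SSSSSSS1
Why: Sulfur insertion into the vinyl Grignard reagent should give the ethenethiolate, whose S-alkylation by the primary bromide (SN2) places the future dienophile on C2' without touching the C1' stereocentre.

Step 3
Reactants: 6 (2R)-3-(ethenylsulfanyl)-2-methylpropan-1-ol
Product: 7 (2S)-1-(ethenylsulfanyl)-3-iodo-2-methylpropane
Conditions: PPh3, I2, imidazole, CH2Cl2, 0 °C (phosphonium iodide preformed)
Reagents that add atoms: iodine, II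
Why: Appel-type iodination converts the primary alcohol into the iodide needed for zinc insertion; preforming the phosphonium iodide keeps free iodine away from the vinyl sulfide, and the stereocentre one carbon away is unaffected.

Step 4
Reactants: 7 (2S)-1-(ethenylsulfanyl)-3-iodo-2-methylpropane; 2 2-bromo-6-[(triisopropylsilyl)oxy]benzaldehyde
Product: 9 2-[(2R)-3-(ethenylsulfanyl)-2-methylpropyl]-6-[(triisopropylsilyl)oxy]benzaldehyde, via alkylzinc iodide 8 (not isolated)
Conditions: Zn dust, LiCl, THF, 40 °C; then 2, Pd(OAc)2 (cat.), SPhos, THF, 50 °C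
Reagents that add atoms: none
Why: LiCl-assisted zinc insertion followed by Negishi sp3–sp2 coupling joins C1 to ring A; alkylzinc halides tolerate the free aldehyde and SPhos makes reductive elimination faster than β-hydride elimination, so C1' should keep its configuration.

Step 5
Reactants: 9 2-[(2R)-3-(ethenylsulfanyl)-2-methylpropyl]-6-[(triisopropylsilyl)oxy]benzaldehyde
Product: 10 2-[(2R)-3-(ethenylsulfinyl)-2-methylpropyl]-6-[(triisopropylsilyl)oxy]benzaldehyde
Conditions: NaIO4, MeOH–H2O, 0 → 23 °C
Reagents that add atoms: sodium periodate, [Na+].[O-]I(=O)(=O)=O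
Why: Periodate oxidation stops at the sulfoxide and leaves the aldehyde alone; it turns the vinyl group into an electron-poor dienophile and provides the α-acidity used in step 10, while the new sulfur centre (mixture) is inconsequential.

Step 6
Reactants: 10 2-[(2R)-3-(ethenylsulfinyl)-2-methylpropyl]-6-[(triisopropylsilyl)oxy]benzaldehyde
Product: 12 tricyclic hydroxy sulfoxide (1S,4S,1'R), via photoenol 11 (not isolated)
Conditions: hν (365 nm), degassed benzene (0.005 M), 23 °C
Reagents that add atoms: none
Why: Excitation of the aryl aldehyde (n,π*) lets its oxygen abstract a hydrogen from the ortho benzylic CH2 (C1) through a six-membered transition state, and the resulting biradical relaxes to the hydroxy-o-quinodimethane 11 (diene C4=C4a–C8a=C1), which the tethered vinyl sulfoxide captures in a suprafacial [4+2] cycloaddition that forms C1–C2 and C3–C4 and restores the aromaticity of ring A; the closest known reaction type is the intramolecular photoenolization/Diels–Alder reaction of o-alkylbenzaldehydes carrying a tethered electron-poor alkene. Ring B is closed by the [4+2] cycloaddition itself (two σ bonds at the diene termini), and the temporary thiolane S-oxide ring is closed in the same event as the three-atom tether ring fused across C1–C2. The new C1 centre is controlled by the C1' stereocentre: to avoid allylic 1,3-strain with the peri C8–H the C1'–H eclipses the C1=C8a bond, the methyl points away and the C2'–S arm carries the dienophile to the opposite diene face, which should give the (1S) configuration of the target. The C4 carbinol centre follows from the outward hydroxyl of the only long-lived dienol and is erased in step 13, while the centres at sulfur and C2 are uncontrolled and are removed in step 11. The step needs diene-face selectivity, secured by the tether together with the C1' stereocentre, and regiochemistry (C2 to C1, C3 to C4), which the tether enforces because the other orientation would require a bridged ring. Dienol geometries that cannot cyclize revert to 10 by 1,5-hydrogen shift and are recycled under the irradiation.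

Step 7
Reactants: 13 (2S)-3-bromo-2-methylpropan-1-ol
Product: 14 {[(2S)-3-bromo-2-methylpropyl]oxy}(tert-butyl)dimethylsilane
Conditions: TBSCl, imidazole, CH2Cl2, 23 °C
Reagents that add atoms: tert-butyldimethylsilyl chloride, CC(C)(C)[Si](C)(C)Cl
Why: Silyl ether formation protects the future C6' hydroxyl through the organometallic steps; the stereocentre (future C5') is not involved.

Step 8
Reactants: 14 {[(2S)-3-bromo-2-methylpropyl]oxy}(tert-butyl)dimethylsilane
Product: 16 (3R)-4-{[tert-butyl(dimethyl)silyl]oxy}-3-methylbutan-1-ol, via Grignard reagent 15 (not isolated)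
Conditions: Mg, THF, 40 °C; then (CH2O)n, 0 → 23 °C; aq NH4Cl
Reagents that add atoms: paraformaldehyde (source of formaldehyde), C=O
Why: Grignard formation and addition to formaldehyde homologates the chain by the carbon that becomes C3'; the stereocentre is untouched.

Step 9
Reactants: 16 (3R)-4-{[tert-butyl(dimethyl)silyl]oxy}-3-methylbutan-1-ol
Product: 17 tert-butyl{[(2R)-4-iodo-2-methylbutyl]oxy}dimethylsilane
Conditions: PPh3, I2, imidazole, CH2Cl2, 0 °C
Reagents that add atoms: iodine, II
Why: Appel-type iodination gives the unhindered primary iodide used as the electrophile in step 10; no stereocentre is touched.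

Step 10
Reactants: 12 tricyclic hydroxy sulfoxide (1S,4S,1'R); 17 tert-butyl{[(2R)-4-iodo-2-methylbutyl]oxy}dimethylsilane
Product: 20 C2'-alkylated tricyclic hydroxy sulfoxide, via trimethylsilyl ether 18 (not isolated), via alkylated trimethylsilyl ether 19 (not isolated)
Conditions: N-(trimethylsilyl)imidazole, THF, 23 °C; LDA (2.3 equiv), −78 °C; 17, DMPU, −78 → −40 °C; aq citric acid
Reagents that add atoms: none
Why: After transient O-silylation (which prevents migration of the aryl TIPS group to a C4 alkoxide), kinetic deprotonation of the sulfoxide at the less substituted α-carbon C2' (CH2 rather than the ring-fusion CH) and SN2 alkylation of the α-sulfinyl carbanion attach C3'–C6'; the new C2' centre forms as a mixture and is cleared in step 11.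

Step 11
Reactants: 20 C2'-alkylated tricyclic hydroxy sulfoxide
Product: 21 (1S,4S)-4-[(2S,6R)-7-{[tert-butyl(dimethyl)silyl]oxy}-6-methylheptan-2-yl]-8-[(triisopropylsilyl)oxy]-1,2,3,4-tetrahydronaphthalen-1-ol
Conditions: NiCl2·6H2O, NaBH4, MeOH–THF, 0 °C
Reagents that add atoms: none
Why: Nickel boride formed in situ should deoxygenate the sulfoxide and hydrogenolyse both C–S bonds (reductive desulfurization), leaving CH2 at C2 and C2' and erasing the sulfur, C2 and C2' centres, while C1, C1', C5' and the benzylic alcohol are not touched at 0 °C.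

Step 12
Reactants: 21 desulfurized tetralinol (C8–H)
Product: 22 (1S,4S)-5-bromo-4-[(2S,6R)-7-{[tert-butyl(dimethyl)silyl]oxy}-6-methylheptan-2-yl]-8-[(triisopropylsilyl)oxy]-1,2,3,4-tetrahydronaphthalen-1-ol
Conditions: NBS, MeCN, 0 °C
Reagents that add atoms: N-bromosuccinimide, O=C1CCC(=O)N1Br
Why: Electrophilic aromatic bromination should occur para to the silyloxy group (C8), the ortho position being shielded by the TIPS group; the bromine is the carboxyl precursor and the peri substituent that fixes the conformation in step 13.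

Step 13
Reactants: 22 bromo tetralinol
Product: 23 {[(5S,8R)-4-bromo-5-[(2S,6R)-7-{[tert-butyl(dimethyl)silyl]oxy}-6-methylheptan-2-yl]-8-methyl-5,6,7,8-tetrahydronaphthalen-1-yl]oxy}tri(propan-2-yl)silane
Conditions: AlMe3 (4 equiv), CH2Cl2, −78 → 23 °C
Reagents that add atoms: trimethylaluminium, C[Al](C)C
Why: AlMe3 ionizes the aluminium alkoxide to the o-silyloxy-stabilized benzylic cation and transfers methyl to it (SN1 methylation of a benzylic alcohol); the C1 side chain is held pseudoaxial by the peri C8 bromine and methyl enters along the axial trajectory on the opposite face, which should give the trans-1,4 (4R) product, also the thermodynamically favoured one because an equatorial C4 methyl would clash with the C5 silyloxy group.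

Step 14
Reactants: 23 methylated aryl bromide
Product: 24 2-(trimethylsilyl)ethyl (5R,8S)-8-[(2S,6R)-7-{[tert-butyl(dimethyl)silyl]oxy}-6-methylheptan-2-yl]-5-methyl-4-[(triisopropylsilyl)oxy]-5,6,7,8-tetrahydronaphthalene-1-carboxylate
Conditions: CO (1 atm), Pd(OAc)2 (cat.), Xantphos, Et3N, Me3SiCH2CH2OH, toluene, 90 °C
Reagents that add atoms: carbon monoxide, [C-]#[O+]; 2-(trimethylsilyl)ethanol, C[Si](C)(C)CCO
Why: Pd-catalysed alkoxycarbonylation of the aryl bromide (oxidative addition, CO insertion, alcoholysis) installs the C8 carboxyl directly as its fluoride-labile ester; no stereocentre is involved.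

Step 15
Reactants: 24 fully protected ester
Product: 25 2-(trimethylsilyl)ethyl (5R,8S)-8-[(2S,6R)-7-hydroxy-6-methylheptan-2-yl]-5-methyl-4-[(triisopropylsilyl)oxy]-5,6,7,8-tetrahydronaphthalene-1-carboxylate
Conditions: PPTS, MeOH, 23 °C
Reagents that add atoms: none
Why: Mild acidic methanolysis removes the primary alkyl TBS ether, while the aryl TIPS ether and the silylethyl ester, both stable to weak acid, should remain.

Step 16
Reactants: 25 primary alcohol; 26 4-methylpent-3-enoic acid
Product: 27 2-(trimethylsilyl)ethyl (5R,8S)-5-methyl-8-{(2S,6R)-6-methyl-7-[(4-methylpent-3-enoyl)oxy]heptan-2-yl}-4-[(triisopropylsilyl)oxy]-5,6,7,8-tetrahydronaphthalene-1-carboxylate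
Conditions: PPh3, DIAD, THF, 0 → 23 °C
Reagents that add atoms: none
Why: Mitsunobu esterification activates the alcohol rather than the acid, so the β,γ-unsaturated acid is never converted into an activated acyl species whose α-deprotonation could move the double bond into conjugation; the carbinol carbon is not stereogenic.

Step 17
Reactants: 27 protected target
Product: 28 (5R,8S)-4-hydroxy-5-methyl-8-{(2S,6R)-6-methyl-7-[(4-methylpent-3-enoyl)oxy]heptan-2-yl}-5,6,7,8-tetrahydronaphthalene-1-carboxylic acid (target)
Conditions: TBAF, AcOH (1:1), THF, 0 → 23 °C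
Reagents that add atoms: none
Why: Buffered fluoride cleaves the aryl silyl ether and, by fluoride-induced β-elimination (loss of ethene and Me3SiF), the silylethyl ester in one operation, under conditions too mild to hydrolyse or isomerize the side-chain ester.

**Compound list**

1 | 2-bromo-6-hydroxybenzaldehyde | O=Cc1c(O)cccc1Br | starting material
2 | 2-bromo-6-[(triisopropylsilyl)oxy]benzaldehyde | O=Cc1c(O[Si](C(C)C)(C(C)C)C(C)C)cccc1Br | intermediate
3 | (2R)-3-bromo-2-methylpropan-1-ol | BrC[C@H](C)CO | starting material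
4 | vinylmagnesium bromide | C=C[Mg]Br | starting material
5 | bromomagnesium ethenethiolate | C=CS[Mg]Br | intermediate
6 | (2R)-3-(ethenylsulfanyl)-2-methylpropan-1-ol | C=CSC[C@H](C)CO | intermediate
7 | (2S)-1-(ethenylsulfanyl)-3-iodo-2-methylpropane | C=CSC[C@H](C)CI | intermediate
8 | [(2S)-3-(ethenylsulfanyl)-2-methylpropyl]zinc iodide | C=CSC[C@H](C)C[Zn]I | intermediate
9 | 2-[(2R)-3-(ethenylsulfanyl)-2-methylpropyl]-6-[(triisopropylsilyl)oxy]benzaldehyde | C=CSC[C@H](C)Cc1cccc(O[Si](C(C)C)(C(C)C)C(C)C)c1C=O | intermediate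
10 | 2-[(2R)-3-(ethenylsulfinyl)-2-methylpropyl]-6-[(triisopropylsilyl)oxy]benzaldehyde (both sulfur epimers) | C=CS(=O)C[C@H](C)Cc1cccc(O[Si](C(C)C)(C(C)C)C(C)C)c1C=O | intermediate
11 | photoenol: 6-(hydroxymethylidene)-5-[(2R)-3-(ethenylsulfinyl)-2-methylpropylidene]-1-[(triisopropylsilyl)oxy]cyclohexa-1,3-diene, hydroxyl and side chain both outward | O/C=C1\C(O[Si](C(C)C)(C(C)C)C(C)C)=CC=C/C1=C\[C@@H](C)CS(=O)C=C | intermediate
12 | tricyclic hydroxy sulfoxide: (1S,4S)-4-hydroxy-5-[(triisopropylsilyl)oxy]tetralin bridged from C1 to C2 by –CH(CH3)–CH2–S(O)– (1'R; thiolane S-oxide ring C1–C1'–C2'–S–C2; epimers at S and C2) | C[C@H]1CS(=O)C2C[C@H](O)c3c(O[Si](C(C)C)(C(C)C)C(C)C)cccc3[C@H]12 | intermediate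
13 | (2S)-3-bromo-2-methylpropan-1-ol | OC[C@H](C)CBr | starting material
14 | {[(2S)-3-bromo-2-methylpropyl]oxy}(tert-butyl)dimethylsilane | CC(C)(C)[Si](C)(C)OC[C@H](C)CBr | intermediate
15 | [(2S)-3-{[tert-butyl(dimethyl)silyl]oxy}-2-methylpropyl]magnesium bromide | CC(C)(C)[Si](C)(C)OC[C@H](C)C[Mg]Br | intermediate
16 | (3R)-4-{[tert-butyl(dimethyl)silyl]oxy}-3-methylbutan-1-ol | CC(C)(C)[Si](C)(C)OC[C@H](C)CCO | intermediate
17 | tert-butyl{[(2R)-4-iodo-2-methylbutyl]oxy}dimethylsilane | CC(C)(C)[Si](C)(C)OC[C@H](C)CCI | intermediate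
18 | C4 trimethylsilyl ether of 12 | C[C@H]1CS(=O)C2C[C@H](O[Si](C)(C)C)c3c(O[Si](C(C)C)(C(C)C)C(C)C)cccc3[C@H]12 | intermediate
19 | 18 carrying the (3R)-4-{[tert-butyl(dimethyl)silyl]oxy}-3-methylbutyl group on C2' (epimers at C2', S, C2) | C[C@H]1C(CC[C@@H](C)CO[Si](C)(C)C(C)(C)C)S(=O)C2C[C@H](O[Si](C)(C)C)c3c(O[Si](C(C)C)(C(C)C)C(C)C)cccc3[C@H]12 | intermediate
20 | C2'-alkylated tricyclic hydroxy sulfoxide (12 carrying the (3R)-4-silyloxy-3-methylbutyl group on C2') | C[C@H]1C(CC[C@@H](C)CO[Si](C)(C)C(C)(C)C)S(=O)C2C[C@H](O)c3c(O[Si](C(C)C)(C(C)C)C(C)C)cccc3[C@H]12 | intermediate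
21 | (1S,4S)-4-[(2S,6R)-7-{[tert-butyl(dimethyl)silyl]oxy}-6-methylheptan-2-yl]-8-[(triisopropylsilyl)oxy]-1,2,3,4-tetrahydronaphthalen-1-ol | CC(C)(C)[Si](C)(C)OC[C@H](C)CCC[C@H](C)[C@@H]1CC[C@H](O)c2c(O[Si](C(C)C)(C(C)C)C(C)C)cccc21 | intermediate
22 | (1S,4S)-5-bromo-4-[(2S,6R)-7-{[tert-butyl(dimethyl)silyl]oxy}-6-methylheptan-2-yl]-8-[(triisopropylsilyl)oxy]-1,2,3,4-tetrahydronaphthalen-1-ol | CC(C)(C)[Si](C)(C)OC[C@H](C)CCC[C@H](C)[C@@H]1CC[C@H](O)c2c(O[Si](C(C)C)(C(C)C)C(C)C)ccc(Br)c21 | intermediate
23 | {[(5S,8R)-4-bromo-5-[(2S,6R)-7-{[tert-butyl(dimethyl)silyl]oxy}-6-methylheptan-2-yl]-8-methyl-5,6,7,8-tetrahydronaphthalen-1-yl]oxy}tri(propan-2-yl)silane | CC(C)(C)[Si](C)(C)OC[C@H](C)CCC[C@H](C)[C@@H]1CC[C@@H](C)c2c(O[Si](C(C)C)(C(C)C)C(C)C)ccc(Br)c21 | intermediate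
24 | 2-(trimethylsilyl)ethyl (5R,8S)-8-[(2S,6R)-7-{[tert-butyl(dimethyl)silyl]oxy}-6-methylheptan-2-yl]-5-methyl-4-[(triisopropylsilyl)oxy]-5,6,7,8-tetrahydronaphthalene-1-carboxylate | CC(C)(C)[Si](C)(C)OC[C@H](C)CCC[C@H](C)[C@@H]1CC[C@@H](C)c2c(O[Si](C(C)C)(C(C)C)C(C)C)ccc(C(=O)OCC[Si](C)(C)C)c21 | intermediate
25 | 2-(trimethylsilyl)ethyl (5R,8S)-8-[(2S,6R)-7-hydroxy-6-methylheptan-2-yl]-5-methyl-4-[(triisopropylsilyl)oxy]-5,6,7,8-tetrahydronaphthalene-1-carboxylate | OC[C@H](C)CCC[C@H](C)[C@@H]1CC[C@@H](C)c2c(O[Si](C(C)C)(C(C)C)C(C)C)ccc(C(=O)OCC[Si](C)(C)C)c21 | intermediate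
26 | 4-methylpent-3-enoic acid | CC(C)=CCC(=O)O | starting material
27 | 2-(trimethylsilyl)ethyl (5R,8S)-5-methyl-8-{(2S,6R)-6-methyl-7-[(4-methylpent-3-enoyl)oxy]heptan-2-yl}-4-[(triisopropylsilyl)oxy]-5,6,7,8-tetrahydronaphthalene-1-carboxylate | CC(C)=CCC(=O)OC[C@H](C)CCC[C@H](C)[C@@H]1CC[C@@H](C)c2c(O[Si](C(C)C)(C(C)C)C(C)C)ccc(C(=O)OCC[Si](C)(C)C)c21 | intermediate
28 | (5R,8S)-4-hydroxy-5-methyl-8-{(2S,6R)-6-methyl-7-[(4-methylpent-3-enoyl)oxy]heptan-2-yl}-5,6,7,8-tetrahydronaphthalene-1-carboxylic acid | CC(C)=CCC(=O)OC[C@H](C)CCC[C@H](C)[C@@H]1CC[C@@H](C)c2c(O)ccc(C(=O)O)c21 | target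

**Step count**

Total steps: 17. Longest linear sequence: 13 steps (steps 2–6 and 10–17, from 3 to 28).

**Steps most likely to fail**

1. Step 6 (key step). Thermal return of the photoenol to the aldehyde, or photodegradation of the sulfoxide, may outrun intramolecular capture. The tether imposes a regiochemistry opposed to the natural polarization of the dienol and the vinyl sulfoxide, so the cycloaddition is slower than a matched one. Fallback: set out from sulfide 9 and separate diene generation from capture. Irradiation of 9 (365 nm, MeCN, −40 °C) should let the dienol close to the benzocyclobutenol F1. Heating F1 (toluene, 110 °C) reopens it by conrotatory ring opening with the hydroxyl turning outward. The oxy-o-quinodimethane is then regenerated continuously in the ground state, where even the unactivated vinyl sulfide should capture it (thermal intramolecular Diels–Alder of a benzocyclobutene-derived o-quinodimethane) with the same facial control, to give the tricyclic sulfide F2. Oxidation of F2 with NaIO4 returns to the route at 12.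

2. Step 10. Metalation of the sulfoxide may be slow or may occur at the ring-fusion carbon C2, and the α-sulfinyl carbanion may react sluggishly with the unactivated iodide. Fallback: set out from 12, silylated as in step 10 to 18, and change to sulfone carbanion chemistry. Oxidation of 18 with mCPBA gives the sulfone F3, whose more acidic α-CH2 is deprotonated with LiHMDS at −78 °C and alkylated with 17 to give F4. LiAlH4 (Et2O, reflux), which reduces five-membered cyclic sulfones to thiolanes, then gives the thiolane F5 with loss of the trimethylsilyl ether on basic work-up. Nickel boride as in step 11 returns to the route at 21.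

3. Step 13. The benzylic cation may eliminate to the 3,4-dihydronaphthalene instead of accepting methyl, or methyl may be delivered from the wrong face. Fallback: set out from 22 and replace the cation by an o-quinone methide, keeping methyl as the incoming nucleophile. Selective cleavage of the aryl silyl ether (Cs2CO3, DMF–H2O) gives the phenol F6, and Boc2O with catalytic DMAP gives the aryl carbonate F7. MeMgCl (3 equiv, THF, −78 → 0 °C) deprotonates the C4 alcohol; the carbonate migrates to the benzylic oxygen and is expelled to give the o-quinone methide, and a second equivalent adds to C4 along the axial trajectory anti to the C1 side chain to give the trans phenol F8. Resilylation (TIPSCl, imidazole) returns to the route at 23.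

**Further compounds**

F1 | step 6 | benzocyclobutenol: 8-[(2R)-1-(ethenylsulfanyl)propan-2-yl]-5-[(triisopropylsilyl)oxy]bicyclo[4.2.0]octa-1,3,5-trien-7-ol | OC1c2c(O[Si](C(C)C)(C(C)C)C(C)C)cccc2C1[C@@H](C)CSC=C
F2 | step 6 | tricyclic hydroxy sulfide (12 without the sulfoxide oxygen; epimers at C2) | C[C@H]1CSC2C[C@H](O)c3c(O[Si](C(C)C)(C(C)C)C(C)C)cccc3[C@H]12
F3 | step 10 | tricyclic sulfone trimethylsilyl ether (S,S-dioxide of 18) | C[C@H]1CS(=O)(=O)C2C[C@H](O[Si](C)(C)C)c3c(O[Si](C(C)C)(C(C)C)C(C)C)cccc3[C@H]12
F4 | step 10 | C2'-alkylated sulfone trimethylsilyl ether | C[C@H]1C(CC[C@@H](C)CO[Si](C)(C)C(C)(C)C)S(=O)(=O)C2C[C@H](O[Si](C)(C)C)c3c(O[Si](C(C)C)(C(C)C)C(C)C)cccc3[C@H]12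
F5 | step 10 | C2'-alkylated tricyclic hydroxy thiolane | C[C@H]1C(CC[C@@H](C)CO[Si](C)(C)C(C)(C)C)SC2C[C@H](O)c3c(O[Si](C(C)C)(C(C)C)C(C)C)cccc3[C@H]12
F6 | step 13 | (5S,8S)-4-bromo-5-[(2S,6R)-7-{[tert-butyl(dimethyl)silyl]oxy}-6-methylheptan-2-yl]-5,6,7,8-tetrahydronaphthalene-1,8-diol | CC(C)(C)[Si](C)(C)OC[C@H](C)CCC[C@H](C)[C@@H]1CC[C@H](O)c2c(O)ccc(Br)c21
F7 | step 13 | tert-butyl aryl carbonate of F6 (phenolic oxygen acylated, C4 hydroxyl free) | CC(C)(C)[Si](C)(C)OC[C@H](C)CCC[C@H](C)[C@@H]1CC[C@H](O)c2c(OC(=O)OC(C)(C)C)ccc(Br)c21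
F8 | step 13 | (5S,8R)-4-bromo-5-[(2S,6R)-7-{[tert-butyl(dimethyl)silyl]oxy}-6-methylheptan-2-yl]-8-methyl-5,6,7,8-tetrahydronaphthalen-1-ol | CC(C)(C)[Si](C)(C)OC[C@H](C)CCC[C@H](C)[C@@H]1CC[C@@H](C)c2c(O)ccc(Br)c21
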